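**Retrosynthetic overview**
- Target 12 ⇒ lactone (R)-8 + benzyl bromide 9: the C3–CH2Ar′ bond is made last by enolate alkylation anti to the C4 substituent, and the phenol silyl ether is cleaved in the same pot.
- (R)-8 ⇒ prochiral cyclobutanone 6: desymmetrising oxygen insertion forms the lactone C–O bond and sets C4 (key step).
- 6 ⇒ allylarene 2 + dichloroketene (from 3): [2+2] cycloaddition, then dechlorination.
- 2 ⇒ methoxyeugenol 1 by O-silylation.
- Ring order: the cyclobutanone is built first (step 2) and expanded to the γ-lactone (step 3); both arene rings are bought.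

Assumption: the SMILES is read as the trans-(3R,4R) lactone; 4-allyl-2,6-dimethoxyphenol and 3,4,5-trimethoxybenzyl bromide are bought; compound numbers follow the forward route.

**Step 1**
Reactants: 1 4-allyl-2,6-dimethoxyphenol (methoxyeugenol)
Product: 2 (4-allyl-2,6-dimethoxyphenoxy)(tert-butyl)dimethylsilane
Conditions: TBSCl (1.2 equiv), imidazole (2.5 equiv), DMF, 25 °C
Reagents that add atoms: tert-butyldimethylsilyl chloride, CC(C)(C)[Si](C)(C)Cl
Why: Imidazole-mediated O-silylation masks the phenol, which would otherwise be acylated by Cl3CCOCl/dichloroketene in step 2 and consume base in step 4; no stereocentre is involved.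

**Step 2**
Reactants: 2 (4-allyl-2,6-dimethoxyphenoxy)(tert-butyl)dimethylsilane; 3 trichloroacetyl chloride
Product: 6 3-[4-(tert-butyldimethylsilyloxy)-3,5-dimethoxybenzyl]cyclobutan-1-one, via dichloroketene 4 (not isolated), via dichlorocyclobutanone 5 (not isolated)
Conditions: Cl3CCOCl (2 equiv), Zn–Cu (3 equiv), Et2O–DME, 25→35 °C; filter, concentrate; then Zn dust, AcOH, 25→50 °C
Reagents that add atoms: none
Why: The [2+2] ketene–alkene cycloaddition of in-situ dichloroketene is regioselective (terminal alkene carbon bonds to the ketene carbonyl carbon) for the 2,2-dichloro-3-substituted cyclobutanone, and Zn/AcOH reductive dechlorination of the crude adduct gives the achiral, prochiral 3-substituted cyclobutanone, so no stereocontrol is needed here.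

**Step 3**
Reactants: 6 3-[4-(tert-butyldimethylsilyloxy)-3,5-dimethoxybenzyl]cyclobutan-1-one
Product: 8 (R)-4-[4-(tert-butyldimethylsilyloxy)-3,5-dimethoxybenzyl]dihydrofuran-2(3H)-one, via Criegee adduct 7 (not isolated)
Conditions: confined chiral imidodiphosphoric acid (5 mol %), 35 % aq. H2O2 (1.5 equiv), CHCl3, −40 °C
Reagents that add atoms: hydrogen peroxide, OO
Why: Proposed new method: a confined chiral imidodiphosphoric acid (two 3,3′-bis(2,4,6-triethylphenyl)-BINOL units on a P–N–P core) is proposed to catalyse a desymmetrising Baeyer–Villiger oxidation with aqueous H2O2 — the acid adds H2O2 to the strained ketone to give Criegee adduct 7, held by two hydrogen bonds (P=O···HO and P–OH···OOH) inside the chiral pocket with the arylmethyl arm forced out through the pocket mouth, so only one of the two enantiotopic ring CH2 groups can lie antiperiplanar to the O–O bond and migrate to oxygen with strain release, forming the lactone C–O bond and setting C4 as R (the sense of induction cannot be predicted, so the catalyst antipode that gives R is chosen in a test run with each enantiomer); the closest known reactions are the chiral BINOL-phosphoric-acid-catalysed Baeyer–Villiger desymmetrisation of 3-substituted cyclobutanones with H2O2 (good ee for 3-aryl, only moderate for 3-benzyl groups, the gap addressed here) and confined imidodiphosphoric-acid-catalysed sulfoxidation with aqueous H2O2.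

**Step 4**
Reactants: 8 (R)-4-[4-(tert-butyldimethylsilyloxy)-3,5-dimethoxybenzyl]dihydrofuran-2(3H)-one; 9 3,4,5-trimethoxybenzyl bromide
Product: 12 (3R,4R)-4-(4-hydroxy-3,5-dimethoxybenzyl)-3-(3,4,5-trimethoxybenzyl)dihydrofuran-2(3H)-one, via lithium enolate 10 (not isolated), via silylated trans-lactone 11 (not isolated)
Conditions: LiHMDS (1.1 equiv), THF–DMPU, −78 °C; 9 (1.05 equiv), −78→−40 °C; then AcOH (3 equiv), TBAF (1.5 equiv), 0 °C
Reagents that add atoms: none
Why: Lithium enolate alkylation (SN2) of a β-substituted γ-butyrolactone occurs anti to the C4 arylmethyl group and gives the trans (3R,4R) product, which is also the thermodynamic epimer, and AcOH-buffered fluoride then cleaves the aryl silyl ether without O-benzylation of the freed phenol.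

**Compound list**
1 | 4-allyl-2,6-dimethoxyphenol (methoxyeugenol) | C=CCc1cc(OC)c(O)c(OC)c1 | starting material
2 | (4-allyl-2,6-dimethoxyphenoxy)(tert-butyl)dimethylsilane | C=CCc1cc(OC)c(O[Si](C)(C)C(C)(C)C)c(OC)c1 | intermediate
3 | trichloroacetyl chloride | ClC(Cl)(Cl)C(Cl)=O | starting material
4 | dichloroketene | ClC(Cl)=C=O | intermediate (not isolated)
5 | 2,2-dichloro-3-[4-(tert-butyldimethylsilyloxy)-3,5-dimethoxybenzyl]cyclobutan-1-one (racemic) | COc1cc(CC2CC(=O)C2(Cl)Cl)cc(OC)c1O[Si](C)(C)C(C)(C)C | intermediate (not isolated)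
6 | 3-[4-(tert-butyldimethylsilyloxy)-3,5-dimethoxybenzyl]cyclobutan-1-one (achiral) | COc1cc(CC2CC(=O)C2)cc(OC)c1O[Si](C)(C)C(C)(C)C | intermediate
7 | 1-hydroperoxy-3-[4-(tert-butyldimethylsilyloxy)-3,5-dimethoxybenzyl]cyclobutan-1-ol (Criegee adduct) | COc1cc(CC2CC(O)(OO)C2)cc(OC)c1O[Si](C)(C)C(C)(C)C | intermediate (not isolated)
8 | (R)-4-[4-(tert-butyldimethylsilyloxy)-3,5-dimethoxybenzyl]dihydrofuran-2(3H)-one | COc1cc(C[C@H]2COC(=O)C2)cc(OC)c1O[Si](C)(C)C(C)(C)C | intermediate
9 | 3,4,5-trimethoxybenzyl bromide | COc1cc(CBr)cc(OC)c1OC | starting material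
10 | lithium (4R)-4-[4-(tert-butyldimethylsilyloxy)-3,5-dimethoxybenzyl]-4,5-dihydrofuran-2-olate | COc1cc(C[C@H]2COC(O[Li])=C2)cc(OC)c1O[Si](C)(C)C(C)(C)C | intermediate (not isolated)
11 | (3R,4R)-4-[4-(tert-butyldimethylsilyloxy)-3,5-dimethoxybenzyl]-3-(3,4,5-trimethoxybenzyl)dihydrofuran-2(3H)-one | COc1cc(C[C@H]2COC(=O)[C@@H]2Cc2cc(OC)c(OC)c(OC)c2)cc(OC)c1O[Si](C)(C)C(C)(C)C | intermediate (not isolated)
12 | (3R,4R)-4-(4-hydroxy-3,5-dimethoxybenzyl)-3-(3,4,5-trimethoxybenzyl)dihydrofuran-2(3H)-one | COc1cc(C[C@H]2COC(=O)[C@@H]2Cc2cc(OC)c(OC)c(OC)c2)cc(OC)c1O | target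

**Step count**
Total steps: 4. Longest linear sequence: 4.

**Steps most likely to fail**

Step 3 (the proposed new Baeyer–Villiger desymmetrisation) may give low conversion or low ee with this bulky substrate. The fallback uses known chemistry and sets out from 6. Enantioselective deprotonation with a chiral lithium bis(1-phenylethyl)amide and in-situ TMSCl (THF, −100 °C; amide antipode chosen for the R product) gives the (R)-trimethylsilyl enol ether F1. Ozonolysis (O3, CH2Cl2–MeOH, −78 °C) with NaBH4 work-up gives (R)-3-[4-(tert-butyldimethylsilyloxy)-3,5-dimethoxybenzyl]-4-hydroxybutanoic acid F2, which lactonises on acidification and comes back to the route at 8.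

Step 2 may suffer from sluggish addition of dichloroketene to a monosubstituted alkene, or from ZnCl2 attack on the silyl ether. The fallback sets out from 2 and uses a keteniminium [2+2] cycloaddition (N,N-dimethylacetamide, Tf2O, 2,4,6-collidine, 1,2-dichloroethane, reflux). This gives the cyclobutaniminium triflate F3, which aqueous NaHCO3 hydrolyses to the ketone, coming back to the route at 6.

Step 4 may give incomplete or double alkylation, or O-benzylation during the one-pot desilylation. The fallback sets out from 8. Aldol addition of its lithium enolate to 3,4,5-trimethoxybenzaldehyde (COc1cc(C=O)cc(OC)c1OC; THF, −78 °C) gives the trans aldol adduct F4 as a mixture of carbinol epimers. Hydrogenolysis of the electron-rich benzylic C–OH (H2, Pd/C, AcOH, trace HClO4) comes back to the route at 11, which is desilylated with TBAF/AcOH as in step 4 to give 12.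

**Further compounds**
F1 | step 3 | tert-butyl{2,6-dimethoxy-4-[((1R)-3-(trimethylsilyloxy)cyclobut-2-en-1-yl)methyl]phenoxy}dimethylsilane | COc1cc(C[C@@H]2CC(O[Si](C)(C)C)=C2)cc(OC)c1O[Si](C)(C)C(C)(C)C
F2 | step 3 | (R)-3-[4-(tert-butyldimethylsilyloxy)-3,5-dimethoxybenzyl]-4-hydroxybutanoic acid | COc1cc(C[C@H](CC(=O)O)CO)cc(OC)c1O[Si](C)(C)C(C)(C)C
F3 | step 2 | N-{3-[4-(tert-butyldimethylsilyloxy)-3,5-dimethoxybenzyl]cyclobutylidene}-N-methylmethanaminium trifluoromethanesulfonate | COc1cc(CC2CC(=[N+](C)C)C2)cc(OC)c1O[Si](C)(C)C(C)(C)C.[O-]S(=O)(=O)C(F)(F)F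
F4 | step 4 | (3S,4R)-4-[4-(tert-butyldimethylsilyloxy)-3,5-dimethoxybenzyl]-3-[hydroxy(3,4,5-trimethoxyphenyl)methyl]dihydrofuran-2(3H)-one (carbinol epimers) | COc1cc(C[C@H]2COC(=O)[C@@H]2C(O)c2cc(OC)c(OC)c(OC)c2)cc(OC)c1O[Si](C)(C)C(C)(C)C
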